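**Retrosynthetic overview**
1. 14 ⇐ 10 + 11 (step 7): the benzyl cation from 11 alkylates the enol ether β-carbon of 10 (C8–C9 bond) while ring carbon C3 shifts from the tertiary ether carbon to the exocyclic carbon (future C4). The cyclopentenone ring thereby becomes the six-membered dienone ring, the only ring the route forms (arene and five-membered ring are bought).
2. Enabling feature: in 10 the ring carbon that becomes C5 is a tertiary methyl ether bearing the 1-methoxyprop-1-enyl group (future C4=C8), flanked by vinylic C3 and by the CH2 (C6) α to the C1 ketone. The O-stabilised cation at C4 draws C3 over, and the C5 oxocarbenium then sheds the C6 proton, so the C4(OMe)–C5(OMe)=C6–C1=O array of 14 arises directly.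
3. 10 ⇐ 3 + 5: addition of α-lithiated (E)-1-methoxypropene anti to the silyloxy group, O-methylation, desilylation, oxidation (the silyloxy centre relays chirality and is then erased).
4. 3 ⇐ 1 (commercial, R): conjugate allylation with silyl trapping, then Saegusa–Ito oxidation; 5 ⇐ allyl methyl ether 4 by E-selective isomerisation.

Key step: step 7

Remark: locants used for 14 are ring C1 (C=O), C2 (allyl), C3 (=CH), C4 (quaternary, OMe), C5 (=C–OMe), C6 (=CH), side chain C8 (CH–CH3) and C9 (benzylic CH2); 14 is 4S,8S. Ether 5 is assumed not to be sold as the pure E isomer and is therefore made.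

Step 1
Reactants: 1 (R)-4-[(tert-butyldimethylsilyl)oxy]cyclopent-2-en-1-one
Product: 2 tert-butyl{[(1R,2R)-2-allyl-4-[(trimethylsilyl)oxy]cyclopent-3-en-1-yl]oxy}dimethylsilane
Conditions: allylMgBr, CuBr·SMe2 (1 equiv), TMSCl, THF, −78 °C; Et3N/pentane work-up, used crude
Reagents that add atoms: allylmagnesium bromide C=CC[Mg]Br; chlorotrimethylsilane C[Si](C)(C)Cl
Why: Organocopper conjugate addition accelerated by TMSCl should place the allyl group on the β-carbon anti to the silyloxy group (as in three-component couplings on this enone) and fix the enolate regiospecifically as its TMS enol ether; the new allyl-bearing centre is removed again in step 2.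

Step 2
Reactants: 2 tert-butyl{[(1R,2R)-2-allyl-4-[(trimethylsilyl)oxy]cyclopent-3-en-1-yl]oxy}dimethylsilane
Product: 3 (R)-3-allyl-4-[(tert-butyldimethylsilyl)oxy]cyclopent-2-en-1-one
Conditions: Pd(OAc)2 (1.05 equiv), MeCN, rt
Reagents that add atoms: none
Why: Saegusa–Ito oxidation: palladation of the silyl enol ether and syn β-hydride elimination can only take the hydrogen on the allyl-bearing carbon, which returns the enone with the allyl group on its β-carbon and leaves the silyloxy stereocentre untouched.

Step 3
Reactants: 4 allyl methyl ether (3-methoxyprop-1-ene)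
Product: 5 (E)-1-methoxyprop-1-ene
Conditions: [Ir(cod)(PMePh2)2]PF6 (0.5 mol %, activated with H2), THF, rt; distilled
Reagents that add atoms: none
Why: Iridium hydride catalysed allyl-to-propenyl ether isomerisation is known to give trans-propenyl ethers selectively; no stereocentre is formed, but this E geometry later fixes the relative configuration C4/C8.

Step 4
Reactants: 5 (E)-1-methoxyprop-1-ene; 3 (R)-3-allyl-4-[(tert-butyldimethylsilyl)oxy]cyclopent-2-en-1-one
Product: 8 tert-butyl{[(1R,4S)-2-allyl-4-methoxy-4-[(E)-1-methoxyprop-1-en-1-yl]cyclopent-2-en-1-yl]oxy}dimethylsilane, via (E)-(1-methoxyprop-1-en-1-yl)lithium 6 (not isolated), via tertiary lithium alkoxide 7 (not isolated)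
Conditions: 5 (2 equiv), t-BuLi, THF–pentane, −78 → −10 °C; 3, −78 °C; MeOTf, −78 → −20 °C; Et3N quench
Reagents that add atoms: methyl trifluoromethanesulfonate COS(=O)(=O)C(F)(F)F
Why: Oxygen-directed α-lithiation of the vinyl ether gives the configurationally stable vinyllithium 6 (Li cis to the methyl), its 1,2-addition to the enone carbonyl should occur anti to the silyloxy group (tertiary carbinol centre S, new C–O bond cis to OTBS), and alkoxide 7 is O-methylated (Williamson type) at low temperature before silyl migration can compete; the minor carbinol epimer must be removed here, because after step 6 it would become the enantiomer of 10.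

Step 5
Reactants: 8 tert-butyl{[(1R,4S)-2-allyl-4-methoxy-4-[(E)-1-methoxyprop-1-en-1-yl]cyclopent-2-en-1-yl]oxy}dimethylsilane
Product: 9 (1R,4S)-2-allyl-4-methoxy-4-[(E)-1-methoxyprop-1-en-1-yl]cyclopent-2-en-1-ol
Conditions: TBAF, THF, 0 °C
Reagents that add atoms: none
Why: Fluoride-induced desilylation is basic enough to leave the enol ether and the tertiary allylic methyl ether intact and touches no stereocentre.

Step 6
Reactants: 9 (1R,4S)-2-allyl-4-methoxy-4-[(E)-1-methoxyprop-1-en-1-yl]cyclopent-2-en-1-ol
Product: 10 (S)-2-allyl-4-methoxy-4-[(E)-1-methoxyprop-1-en-1-yl]cyclopent-2-en-1-one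
Conditions: MnO2, CH2Cl2, rt; chromatography on Et3N-deactivated silica
Reagents that add atoms: none
Why: Allylic alcohol oxidation with MnO2 under neutral conditions should give the enone without hydrolysing the enol ether; the relay stereocentre is deliberately erased and the tertiary ether centre (S) now carries all the chirality.

Step 7
Reactants: 10 (S)-2-allyl-4-methoxy-4-[(E)-1-methoxyprop-1-en-1-yl]cyclopent-2-en-1-one; 11 3,4-dimethoxybenzyl chloride
Product: 14 (4S)-2-allyl-4-[(2S)-1-(3,4-dimethoxyphenyl)propan-2-yl]-4,5-dimethoxycyclohexa-2,5-dien-1-one, via 3,4-dimethoxybenzyl triflate 12 (not isolated), via ring-enlarged C5 oxocarbenium triflate 13 (not isolated)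
Conditions: AgOTf (1.2 equiv), 2,6-di-tert-butyl-4-methylpyridine (1.5 equiv), 4 Å MS, CH2Cl2, −78 → −30 °C, slow addition of 11
Reagents that add atoms: none
Why: Proposed new method: AgOTf turns 11 into triflate 12, whose benzylic cation is attacked by the enol ether β-carbon (C8) of 10 on the face opposite the aligned ring bond, and as oxocarbenium character builds at C4 the vinylic ring carbon C3 shifts suprafacially from the tertiary ether carbon to C4, so the cyclopentenone is enlarged by this exocyclic carbon (a 1,2-shift, no ring is closed by cyclisation); the ring oxocarbenium 13 at C5 then loses the C6 proton (α to the C1 ketone) to the hindered pyridine and gives the vinylogous ester of 14. The closest known reaction types are electrophile-induced semipinacol ring expansions of 1-(1-alkoxyvinyl)cycloalkanols (proton or halonium triggered, anti addition of electrophile and migrating carbon) and Lewis-acid alkylation of enol ethers by benzylic halides; new are the carbon electrophile, the methyl ether in place of the free carbinol (which delivers the methyl enol ether directly) and the five-to-six enlargement by a vinylic migrating carbon. C4 is controlled by chirality transfer from the tertiary ether centre of 10, which is itself destroyed: the reactive rotamer should hold the ring C–OMe bond in the enol ether plane beside C8 (smallest group next to the cis methyl, least allylic 1,3-strain, C–O dipoles opposed), which puts C3 on the face that leads to 4S and the C6 methylene on the other. C8 is controlled by the E geometry of the enol ether together with anti addition (benzyl to C8, C3 to C4 from opposite faces), which gives the like 4S,8S pair. The step needs alkylation at the enol ether rather than at the allyl group or an arene (the enol ether is by far the strongest π nucleophile and 11 is added slowly), migration of sp2 C3 rather than the α-keto methylene C6, and a shift that keeps pace with C–C bond formation. The irreversible proton loss from C6 to the conjugated vinylogous ester is the driving force.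

**Compound list**
1 | (R)-4-[(tert-butyldimethylsilyl)oxy]cyclopent-2-en-1-one | O=C1C=C[C@H](O[Si](C)(C)C(C)(C)C)C1 | starting material
2 | tert-butyl{[(1R,2R)-2-allyl-4-[(trimethylsilyl)oxy]cyclopent-3-en-1-yl]oxy}dimethylsilane | C=CC[C@@H]1C=C(O[Si](C)(C)C)C[C@H]1O[Si](C)(C)C(C)(C)C | intermediate
3 | (R)-3-allyl-4-[(tert-butyldimethylsilyl)oxy]cyclopent-2-en-1-one | C=CCC1=CC(=O)C[C@H]1O[Si](C)(C)C(C)(C)C | intermediate
4 | allyl methyl ether (3-methoxyprop-1-ene) | C=CCOC | starting material
5 | (E)-1-methoxyprop-1-ene | C/C=C/OC | intermediate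
6 | (E)-(1-methoxyprop-1-en-1-yl)lithium (Li cis to methyl) | C/C=C(/OC)[Li] | intermediate
7 | lithium (1S,4R)-3-allyl-4-[(tert-butyldimethylsilyl)oxy]-1-[(E)-1-methoxyprop-1-en-1-yl]cyclopent-2-en-1-olate | C=CCC1=C[C@]([O-])(/C(OC)=C\C)C[C@H]1O[Si](C)(C)C(C)(C)C.[Li+] | intermediate
8 | tert-butyl{[(1R,4S)-2-allyl-4-methoxy-4-[(E)-1-methoxyprop-1-en-1-yl]cyclopent-2-en-1-yl]oxy}dimethylsilane | C=CCC1=C[C@](OC)(/C(OC)=C\C)C[C@H]1O[Si](C)(C)C(C)(C)C | intermediate
9 | (1R,4S)-2-allyl-4-methoxy-4-[(E)-1-methoxyprop-1-en-1-yl]cyclopent-2-en-1-ol | C=CCC1=C[C@](OC)(/C(OC)=C\C)C[C@H]1O | intermediate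
10 | (S)-2-allyl-4-methoxy-4-[(E)-1-methoxyprop-1-en-1-yl]cyclopent-2-en-1-one | C=CCC1=C[C@](OC)(/C(OC)=C\C)CC1=O | intermediate
11 | 3,4-dimethoxybenzyl chloride | COc1ccc(CCl)cc1OC | starting material
12 | 3,4-dimethoxybenzyl trifluoromethanesulfonate | COc1ccc(COS(=O)(=O)C(F)(F)F)cc1OC | intermediate
13 | ring-enlarged O-methyl oxocarbenium triflate (cation at C5, C6 still CH2, 4S,8S) | C=CCC1=C[C@@](OC)([C@@H](C)Cc2ccc(OC)c(OC)c2)C(=[O+]C)CC1=O.[O-]S(=O)(=O)C(F)(F)F | intermediate
14 | (4S)-2-allyl-4-[(2S)-1-(3,4-dimethoxyphenyl)propan-2-yl]-4,5-dimethoxycyclohexa-2,5-dien-1-one | C=CCC1=C[C@@](OC)([C@@H](C)Cc2ccc(OC)c(OC)c2)C(OC)=CC1=O | target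

Total step count: 7. Longest linear sequence: 6 steps (steps 1, 2, 4, 5, 6, 7).

**Steps most likely to fail**

Step 7 (proposed new method). The 1,2-shift of the electron-poor vinylic carbon may lag behind C–C bond formation. The first oxocarbenium ion would then live long enough to rotate, to lose a proton back to a tetrasubstituted enol ether, or to be captured by the veratryl ring in a Friedel–Crafts closure. This would erode the configuration at C8 and divert material. The fallback uses only known chemistry (oxidative dearomatisation of a para-alkylphenol); it sets out from 11 and returns at 14. Chloride 11 is converted with Mg (THF, 0 °C) into 3,4-dimethoxybenzylmagnesium chloride F1. F1 adds to purchased 1-[4-(benzyloxy)-2-methoxyphenyl]ethan-1-one to give tertiary alcohol 2-[4-(benzyloxy)-2-methoxyphenyl]-1-(3,4-dimethoxyphenyl)propan-2-ol F2. Acid-catalysed dehydration (TsOH, toluene, 80 °C) gives the conjugated stilbene 4-(benzyloxy)-1-[(E)-1-(3,4-dimethoxyphenyl)prop-1-en-2-yl]-2-methoxybenzene F3. Asymmetric hydrogenation of this trisubstituted alkene with an iridium phosphinooxazoline catalyst of the type [Ir(cod)(PHOX)]BArF (H2, CH2Cl2), using the ligand enantiomer that delivers the S product, gives 4-(benzyloxy)-1-[(S)-1-(3,4-dimethoxyphenyl)propan-2-yl]-2-methoxybenzene F4. Hydrogenolysis (H2, Pd/C, EtOAc) frees 4-[(S)-1-(3,4-dimethoxyphenyl)propan-2-yl]-3-methoxyphenol F5. Allyl bromide/K2CO3 (acetone) gives 4-(allyloxy)-1-[(S)-1-(3,4-dimethoxyphenyl)propan-2-yl]-2-methoxybenzene F6. Aromatic Claisen rearrangement (N,N-diethylaniline, 190 °C) to the less hindered ortho position gives 2-allyl-4-[(S)-1-(3,4-dimethoxyphenyl)propan-2-yl]-5-methoxyphenol F7. PhI(OAc)2 in MeOH at 0 °C adds methanol para to the hydroxyl and gives 14. The C8 centre is expected to control C4 only weakly here, so the (4R)-epimer of 14 F8 must be removed by chromatography.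

Step 4. The base may remove an allylic methyl hydrogen instead of the α-vinylic hydrogen, or lithiation may be slow enough that t-BuLi survives. Enone 3 may be enolised instead of attacked, and facial selectivity may be incomplete. The fallback generates 6 by tin–lithium exchange instead of deprotonation; it sets out from 3 and returns at 8. Purchased methoxyallene is lithiated (n-BuLi, THF, −40 °C) and quenched with Bu3SnCl to give tributyl(1-methoxypropa-1,2-dien-1-yl)stannane F9. Diimide (2-nitrobenzenesulfonylhydrazide, Et3N, CH2Cl2) should reduce the terminal C=C from the side away from the stannyl group, placing the new methyl cis to tin, to give (Z)-tributyl(1-methoxyprop-1-en-1-yl)stannane F10. n-BuLi (THF, −78 °C) then gives 6 with retention, free of t-BuLi and of allylic anions. Addition to 3 and methylation with MeOTf as in step 4 give 8.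

Step 2. Palladium hydride may move the allyl double bond into conjugation, divalent palladium may engage the terminal alkene, and the silyloxy group may be lost by elimination. The fallback is a selenoxide elimination; it sets out from 2 and returns at 3. Silyl enol ether 2 is treated with PhSeCl (THF, −78 °C) to give (2R,3S,4R)-3-allyl-4-[(tert-butyldimethylsilyl)oxy]-2-(phenylselanyl)cyclopentan-1-one F11, with selenium anti to the neighbouring allyl group and hence syn to the hydrogen on that carbon. Oxidation with H2O2/pyridine (CH2Cl2, 0 °C) and syn elimination of the selenoxide, which can only take that hydrogen, give 3.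

**Further compounds**
F1 | step 7 | 3,4-dimethoxybenzylmagnesium chloride | COc1ccc(C[Mg]Cl)cc1OC
F2 | step 7 | 2-[4-(benzyloxy)-2-methoxyphenyl]-1-(3,4-dimethoxyphenyl)propan-2-ol | COc1ccc(CC(C)(O)c2ccc(OCc3ccccc3)cc2OC)cc1OC
F3 | step 7 | 4-(benzyloxy)-1-[(E)-1-(3,4-dimethoxyphenyl)prop-1-en-2-yl]-2-methoxybenzene | COc1ccc(/C=C(\C)c2ccc(OCc3ccccc3)cc2OC)cc1OC
F4 | step 7 | 4-(benzyloxy)-1-[(S)-1-(3,4-dimethoxyphenyl)propan-2-yl]-2-methoxybenzene | COc1cc(OCc2ccccc2)ccc1[C@@H](C)Cc1ccc(OC)c(OC)c1
F5 | step 7 | 4-[(S)-1-(3,4-dimethoxyphenyl)propan-2-yl]-3-methoxyphenol | COc1cc(O)ccc1[C@@H](C)Cc1ccc(OC)c(OC)c1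
F6 | step 7 | 4-(allyloxy)-1-[(S)-1-(3,4-dimethoxyphenyl)propan-2-yl]-2-methoxybenzene | C=CCOc1ccc([C@@H](C)Cc2ccc(OC)c(OC)c2)c(OC)c1
F7 | step 7 | 2-allyl-4-[(S)-1-(3,4-dimethoxyphenyl)propan-2-yl]-5-methoxyphenol | C=CCc1cc([C@@H](C)Cc2ccc(OC)c(OC)c2)c(OC)cc1O
F8 | step 7 | (4R)-2-allyl-4-[(2S)-1-(3,4-dimethoxyphenyl)propan-2-yl]-4,5-dimethoxycyclohexa-2,5-dien-1-one (C4 epimer of 14) | C=CCC1=C[C@](OC)([C@@H](C)Cc2ccc(OC)c(OC)c2)C(OC)=CC1=O
F9 | step 4 | tributyl(1-methoxypropa-1,2-dien-1-yl)stannane | C=C=C(OC)[Sn](CCCC)(CCCC)CCCC
F10 | step 4 | (Z)-tributyl(1-methoxyprop-1-en-1-yl)stannane | C/C=C(/OC)[Sn](CCCC)(CCCC)CCCC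
F11 | step 2 | (2R,3S,4R)-3-allyl-4-[(tert-butyldimethylsilyl)oxy]-2-(phenylselanyl)cyclopentan-1-one | C=CC[C@@H]1[C@@H]([Se]c2ccccc2)C(=O)C[C@H]1O[Si](C)(C)C(C)(C)C
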